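At 4.0 min I read the target in each flask, and two of them, Sunday's and Tuesday's, have by then spent 3.0 min at 10 °C.

| flask | substrate | partner | protic impurity | temperature | remark | time |
|---|---|---|---|---|---|---|
| south-east | 0.050 M | 0.045 M | 2.5 mM | 35 °C | run made earlier |  |
| north | 0.050 M | 0.063 M | 2.5 mM | 50 °C | run made earlier |  |
| east | 0.050 M | 0.099 M | 2.5 mM | 35 °C | run made earlier |  |
| Monday's | 0.050 M (in portions, 3, over 3.0 min) | 0.0450 M | 2.50 mM | 50 °C | first portion at the start, last at 3.0 min | 4.0 min |
| Tuesday's | 0.050 M (fed, over 3.0 min) | 0.0450 M | 2.50 mM |  | the addition at 10 °C, then warmed to 50 °C; the feed brings no volume worth counting | 4.0 min |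
| Sunday's | 0.050 M | 0.0450 M | 2.50 mM |  | everything together at the start at 10 °C, warmed to 50 °C at 3.0 min | 4.0 min |
| Saturday's | 0.050 M (fed, over 3.0 min) | 0.0450 M | 2.50 mM | 50 °C | all else is in the flask from the start; the feed brings no volume worth counting | 4.0 min |
| Wednesday's | 0.050 M | 0.0450 M (fed, over 3.0 min) | 2.50 mM | 50 °C | all else is in the flask from the start; the feed brings no volume worth counting | 4.0 min |

- south-east (time / min: target / %, substrate / %): 2.00: 2, 19; 3.00: 6, 18; 5.00: 15, 8; 6.00: 21, 7; 8.00: 22, 2
- north (time / min: target / %, substrate / %): 1.00: 16, 9; 2.00: 29, 4; 3.00: 42, 1; 4.00: 43, 1; 5.00: 41, 0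
- east (time / min: target / %, substrate / %): 2.00: 5, 19; 4.00: 20, 13; 6.00: 32, 11; 8.00: 47, 7; 10.0: 57, 6

(each reading ± 2 percentage points)

* the best flask by amount of target, in percent of the substrate charged; "all alike" if 1.5 percentage points covers them all (Monday's / Tuesday's / Sunday's / Saturday's / Wednesday's / all alike)
* amount of target at the end, in percent of the substrate charged, Monday's
* amount of target at the end, in percent of the substrate charged, Tuesday's
* amount of target at the end, in percent of the substrate charged, Sunday's
* amount of target at the end, in percent of the substrate charged, Saturday's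
* amount of target at the end, in percent of the substrate charged, Wednesday's

- a reading of substrate is of its free form alone

In the north run, at 50 °C, target climbs from 16% at 1.00 min to 42% at 3.00 min with [partner] at 0.063 M, which makes 2.06 /M/min. I call this the warm slope: the share of the charged substrate turned into target per minute for each mole per litre of partner.

Using it, I take the climb as first order in [partner], and that is a rough assumption: between the readings east climbs 1.35 times as fast as south-east on 2.20 times the [partner].

I count the cold time as giving no target, an assumption resting on south-east, which at 35 °C, warmer than 10 °C, and on the same partner charge as Sunday's, has 6% at 3.00 min. So I give Sunday's and Tuesday's each the slope for 1.00 min at the charged 0.0450 M of partner, which gives 9.29%. The same slope held for the whole 4.0 min gives 37.1%, so I place these two flasks below Monday's and Saturday's.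

The forecast, above my figure for both cold flasks, names Saturday's as best, with 31% for Monday's, 18% for Tuesday's, 13% for Sunday's, 38% for Saturday's and 14% for Wednesday's, in its words: “The cold flasks get only one warm minute, so they should give little.”

The flasks give 26.3% for Monday's, 9.15% for Tuesday's, 9.01% for Sunday's, 24.2% for Saturday's and 18.0% for Wednesday's, and the best is Monday's.

    substrate → intermediate A (k = 0.0470 /s, Ea = 81.0 kJ/mol)
    intermediate A → intermediate B (k = 0.0220 /s, Ea = 89.0 kJ/mol)
    substrate + partner ⇌ intermediate C (K = 10.0 /M, k = 0.470 /M/s, Ea = 43.0 kJ/mol, ΔH = −53.0 kJ/mol)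
    partner + intermediate B → intermediate D (k = 3.50 /M/s, Ea = 49.0 kJ/mol)
    intermediate B → side product (k = 0.00780 /s, Ea = 80.0 kJ/mol)
    partner + intermediate D → target (k = 0.550 /M/s, Ea = 40.0 kJ/mol)
    partner + protic impurity → quenched reagent (k = 17.0 /M/s, Ea = 55.0 kJ/mol)
    (constants at 50 °C)

Multiplied by 0.0450 M and the 1.00 min at 50 °C, the warm slope of 2.06 /M/min gives 9.29%, while Sunday's holds 9.01% and Tuesday's, fed during its cold part, holds 9.15%. In Sunday's at 3.24 min, intermediate D is made 9.08 times faster than it is used up, each step taken net. At 4.00 min Sunday's holds 25.9% of intermediate D beside 9.01% of target.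

All runs come from a simulation for substances that don't exist; the scatter is artificial.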